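I have no constants for these flasks, so this note rests on a reading and not on a rate law. The elm flask is charged with 2.80 M of starting material, 1.60 M of partner and 0.0240 M of free catalyst, and it is to be read at 49 h. Partner is its limiting reagent, since its charge is smaller than that of the starting material.

| flask | starting material | partner | free catalyst | time |
|---|---|---|---|---|
| oak | 0.800 M | 1.60 M | 0.0240 M |  |
| ash | 0.480 M | 1.28 M | 0.0240 M |  |
| maple | 1.60 M | 1.60 M | 0.0240 M |  |
| alder | 0.800 M | 2.40 M | 0.0240 M |  |
| elm | 2.80 M | 1.60 M | 0.0240 M | 49 h |

| run | time / h | [product] / M |
|---|---|---|
| oak run | 1.8 | 0.046 |
| oak run | 5.3 | 0.120 |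
| oak run | 10 | 0.211 |
| oak run | 16 | 0.310 |
| oak run | 23 | 0.402 |
| oak run | 31 | 0.477 |
| oak run | 40 | 0.546 |
| oak run | 49 | 0.600 |
| ash run | 1.8 | 0.028 |
| ash run | 5.3 | 0.076 |
| ash run | 10 | 0.135 |
| ash run | 16 | 0.207 |
| ash run | 23 | 0.268 |
| ash run | 31 | 0.316 |
| ash run | 40 | 0.381 |
| ash run | 49 | 0.412 |
| maple run | 1.8 | 0.075 |
| maple run | 5.3 | 0.193 |
| maple run | 10 | 0.333 |
| maple run | 16 | 0.472 |
| maple run | 23 | 0.594 |
| maple run | 31 | 0.692 |
| maple run | 40 | 0.770 |
| maple run | 49 | 0.826 |
| alder run | 1.8 | 0.055 |
| alder run | 5.3 | 0.153 |
| alder run | 10 | 0.275 |
| alder run | 16 | 0.399 |
| alder run | 23 | 0.494 |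
| alder run | 31 | 0.577 |
| alder run | 40 | 0.650 |
| alder run | 49 | 0.713 |

(standard deviation of a reading: 0.006 M)

1. apparent order in [starting material] of the starting rate, round the charge of the oak run (the rate where two percent of its starting material have turned into product) (one fixed amount of product, the same in the runs compared)
2. apparent order in [partner] of the starting rate, round the charge of the oak run (the rate where two percent of its starting material have turned into product)
3. the ash run starts with 0.320 M less of starting material and of partner than the oak run, and with no product. Compared where both hold the same amount of starting material, once fifteen percent of what the ash run was charged with has turned into product, is the ash run faster, slower or alike (within a tenth)?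
4. product in the elm run at 49 h, as a share of the starting material charged

- Overall: starting material + partner -> product, with free catalyst as catalyst.
- Constant volume, constant temperature.
- Readings of a species count what is bound in complexes too.
- An order is taken over about fifteen percent of the charge, up and down.

Oak and maple hold the same partner charge, and maple has twice the starting material, so that pair shows what extra starting material buys. The gain exponent at 49 h reads 0.461; by gain exponent I mean the logarithm of the ratio of product in two flasks of equal partner charge, over the logarithm of the ratio of their starting material, at one fixed time. At 10 h the same pair reads 0.658, so the comparison drifts downward as the flasks age.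

I carry the later value from maple to elm. That gives 1.07 M of product at 49 h, which is 38.2% of the charge and lies below the partner charge. Whoever comes to the bench reads the elm flask at 49 h; from oak to maple the product at that time rose by a factor of 1.38.

The forecast gives 0.75 in starting material, 0.5 in partner, the ash run faster, and 29% for elm, which is lower than my figure. Its ground for the late behaviour reads: “Maple late is far slower than the initial-rate law predicts”.

The simulation gives 0.64 in starting material, 0.71 in partner, the ash run faster, and 36.9% for elm.

    free catalyst + starting material → catalyst-substrate complex (6.516 L mol⁻¹ h⁻¹)
    catalyst-substrate complex + partner → loaded catalyst (1.177 L mol⁻¹ h⁻¹)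
    loaded catalyst → product + free catalyst (0.6408 h⁻¹)
    partner → lost reagent (0.02106 h⁻¹)
    starting material + partner → product (0.01364 L mol⁻¹ h⁻¹)

At the start of the elm run the direct step makes product at 0.0611 M h⁻¹, above the 0.0154 M h⁻¹ that loaded catalyst would release if the whole catalyst charge stood in that form, while partner goes to lost reagent at 0.0337 M h⁻¹. By 49 h the elm run holds 1.03 M of product, its gain exponent from maple stands at 0.398, and partner, lost reagent and loaded catalyst together hold the remaining 0.567 M of the partner charge.

All runs stem from a simulated flask with made-up constants, and the scatter is random.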